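All runs were generated by integration for substances that don't exist, and the scatter is random.

A pitfall: I nearly read the substrate column as what remained. But in Sunday's run at 8.00 h, product plus substrate falls short of the charge by 5.1 percentage points, and the amount asked counts idle adduct as product.

all flasks: substrate 0.50 M

|  | solid reagent | initiator | remark | time |
|---|---|---|---|---|
| Sunday's | 2.5 M | 8.9 mM | run made earlier |  |
| Tuesday's | 2.5 M | 20 mM | run made earlier |  |
| Thursday's | 2.5 M | 47 mM | run made earlier |  |
| winter | 2.50 M | 8.0 mM |  | 10 h |
| autumn | 2.50 M | 15 mM |  | 10 h |
| midnight | 2.50 M | 30 mM |  | 10 h |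
| summer | 2.50 M | 60 mM |  | 10 h |

- Sunday's (time / h: product / %, substrate / %): 0.833: 9.0, 90.0; 2.50: 23.4, 74.1; 5.00: 40.0, 56.9; 8.00: 54.0, 40.9
- Tuesday's (time / h: product / %, substrate / %): 2.00: 26.0, 70.5; 4.00: 45.5, 51.3; 5.00: 52.9, 42.4; 8.00: 68.8, 27.5
- Thursday's (time / h: product / %, substrate / %): 0.833: 17.4, 78.6; 2.50: 44.6, 51.5; 5.00: 67.1, 28.8; 8.00: 80.9, 14.6

(scatter of a reading: 0.5 percentage points)

- a species is counted by the substrate in it: one idle adduct counts as two
- amounts and yields of product count idle adduct too
- given per volume of solution although it is solid: solid reagent
- steps that have been proposed: substrate + product <-> idle adduct; partner + chain carrier -> product + initiating radical; substrate + initiating radical -> chain carrier; solid reagent <-> partner; initiator -> 2 initiating radical; 2 initiating radical -> ended chains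
- at the start none of the solid reagent is in solution
- in an amount of product, one idle adduct counts as one product
- "hardly changes" means that all values lie within two and a half points (for a concentration: within two and a half percent of the largest)

1. amount of product at the end, in percent of the substrate charged for winter, autumn, midnight, summer, in this order
2. how the row runs (falls all the way / rises all the way / falls, then rises / rises, then falls / hardly changes)

So I worked with the remainder, one minus the product fraction. Its negative logarithm is the reach, the number of time constants passed in a pseudo-first-order decay. From the readings at 5.00 h and 8.00 h, I ran each reach straight on to 10 h. Sunday's run gave 0.954, Tuesday's 1.44 and Thursday's 2.02.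

Initiating radicals end in pairs, so I tried the root of c(initiator). Thursday's reach over Sunday's is 2.12, less than the initiator ratio of 5.28 and near its root, 2.30.

I divided each reach by the root of its initiator ratio to 8.0 mM and averaged, which gave 0.882. This is the reduced reach, my estimate of the reach at 10 h of a flask charged with 8.0 mM. Multiplied back by each root, it gave me 58.6%, 70.1%, 81.9% and 91.1%.

The forecast gave 58.5%, 70%, 81% and 90%, a row that rises all the way, on rate constants that “scale with the square root of initiator”.

The flasks gave 59.3%, 70.2%, 81.3% and 90.2%: the row rises all the way.

    substrate + product ⇌ idle adduct, settled at all times (K = 0.440 L mol⁻¹)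
    partner + chain carrier → product + initiating radical (k = 1.30 × 10⁵ L mol⁻¹ min⁻¹)
    substrate + initiating radical → chain carrier (k = 46000 L mol⁻¹ min⁻¹)
    solid reagent ⇌ partner, rate k4*(cs4 - [partner]) while solid is left; crystals form when [partner] > cs4 (solubility = 0.170 M, k = 0.0140 min⁻¹)
    initiator → 2 initiating radical (k = 4.20 × 10⁻⁴ min⁻¹)
    2 initiating radical → ended chains (k = 4.10 × 10⁷ L mol⁻¹ s⁻¹)

Winter's 59.3% is a reduced reach of 0.899, beside my 0.882. Winter's c(initiating radical) at 10.0 h was 3.26 × 10⁻⁸ M and summer's was 8.92 × 10⁻⁸ M, a ratio of 2.74, while the root of their initiator ratio is 2.74. Summer's 90.2% is a reach of 2.32, and divided by that root, a reduced reach of 0.848.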